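**Plan**

1. Cuts: (a) the C6–prenyl bond of the dearomatised ring; (b) the hexanoic acid arm at C8, traced back to (E)-hex-2-enal through a lactone on O7; (c) the C6–CH2 bond to the cyclobutane; (d) the pyranone, from phloroglucinol and 3-methylbut-2-enoic acid; (e) the cyclobutane bond C3'–C4', back to a pyrrolidine built from 2-nitropropane, ethyl 4-oxobutenoate and formaldehyde.
2. Enabling feature: in the cyclobutane (C1' carries isopropenyl, C2' the CH2 link, C3' is the gem-dimethyl carbon, C4' the ring CH2) the C3'–C4' bond joins two carbons that are not stereogenic, and both stereocentres lie one bond away from it. A trans-3,4-disubstituted 2,2-dimethylpyrrolidine therefore already holds all four ring carbons, and loss of N2 from its 1,1-diazene closes the four-membered ring.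
3. Forward order: pyrrolidine ring, cyclobutane (step 4), its two side arms; separately the pyranone on phloroglucinol; an sp2–sp3 coupling joins the halves; the δ-lactone ring brings in the side chain; prenylation dearomatises the carbocycle; lactone opening ends the route.
4. Stereochemistry: C2' (and C1', trans to it) from two amine-catalysed steps (Michael addition, α-hydroxymethylation); the side-chain centre from an amine-catalysed Friedel–Crafts addition; C6 from a ligand-controlled palladium allylation.

Key step: step 4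

Assumption: 29 is drawn as its 5-hydroxy-4,7-dioxo tautomer, and the (1R,2R) ligand of step 15 is assumed to give the (6S) lactone 28; should it favour the C6 epimer, the mirror-image ligand is used instead.

Step 1
Reactants: 1 ethyl (E)-4-oxobut-2-enoate; 2 2-nitropropane
Product: 3 ethyl (2S)-2-(2-nitropropan-2-yl)-4-oxobutanoate
Conditions: (R)-2-[diphenyl(trimethylsilyloxy)methyl]pyrrolidine (10 mol%), PhCO2H (20 mol%), 2 (3 equiv), MeOH, 0 °C to rt
Reagents that add atoms: none
Why: Iminium activation of the enal steers the nitronate of 2 to the ester-bearing β-carbon (organocatalytic Michael addition), and the (R)-catalyst shields one face so that C2 should form as (S); this centre stays epimerisable and is finally needed only trans to its neighbour.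

Step 2
Reactants: 3 ethyl (2S)-2-(2-nitropropan-2-yl)-4-oxobutanoate; 4 formaldehyde
Product: 6 ethyl (2S,3R)-4-[(tert-butyldiphenylsilyl)oxy]-3-formyl-2-(2-nitropropan-2-yl)butanoate, via hydroxy aldehyde 5 (not isolated)
Conditions: aq. HCHO (37%), (S)-2-{bis[3,5-bis(trifluoromethyl)phenyl](trimethylsilyloxy)methyl}pyrrolidine (10 mol%), pH 7 phosphate buffer, toluene, rt; organic phase dried, then t-BuPh2SiCl, imidazole, CH2Cl2, 0 °C
Reagents that add atoms: tert-butyl(chloro)diphenylsilane, CC(C)(C)[Si](Cl)(c1ccccc1)c1ccccc1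
Why: Enamine-catalysed cross-aldol reaction with formaldehyde (α-hydroxymethylation), in which the (S)-diarylprolinol ether blocks one enamine face and should set C3 as (R), followed by silylation before the γ-hydroxy ester can lactonise or dehydrate.

Step 3
Reactants: 6 ethyl (2S,3R)-4-[(tert-butyldiphenylsilyl)oxy]-3-formyl-2-(2-nitropropan-2-yl)butanoate
Product: 8 ethyl (3S,4S)-4-{[(tert-butyldiphenylsilyl)oxy]methyl}-2,2-dimethylpyrrolidine-3-carboxylate, via cyclic imine 7 (not isolated)
Conditions: H2 (4 bar), Raney Ni, EtOH, rt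
Reagents that add atoms: none
Why: Hydrogenation of the tertiary nitro group gives the amine, which condenses with the aldehyde and is reduced further (intramolecular reductive amination) without forming a new stereocentre; C3 stays epimerisable, so any cis material can be equilibrated (NaOEt, EtOH) to the trans ester.

Step 4
Reactants: 8 ethyl (3S,4S)-4-{[(tert-butyldiphenylsilyl)oxy]methyl}-2,2-dimethylpyrrolidine-3-carboxylate
Product: 10 ethyl (1S,4R)-4-{[(tert-butyldiphenylsilyl)oxy]methyl}-2,2-dimethylcyclobutane-1-carboxylate, via 1,1-diazene 9 (not isolated)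
Conditions: PhI(OH)OTs (trivalent iodine, 2.5 equiv), H2NCO2NH4 (8 equiv), CF3CH2OH, 80 °C
Reagents that add atoms: none
Why: Proposed new method: ammonia from the carbamate and PhI(OH)OTs give an iodonitrene that N-aminates the hindered amine, a second equivalent of the trivalent iodine reagent oxidises the hydrazine to 1,1-diazene 9, and loss of N2 (beginning with homolysis of the weaker C–N bond at the tertiary carbon) leaves a singlet 1,4-biradical that collapses to the C2–C3 bond of 10. The closest known reaction type is the iodonitrene-mediated contraction of pyrrolidines that carry aryl or ester groups on the carbons next to nitrogen, together with thermal nitrogen loss from dialkyl 1,1-diazenes; here both radical sites are stabilised by alkyl groups only. The four-membered ring closes by recombination of the tertiary and the primary radical terminus, not by polar displacement at a tertiary carbon. No stereocentre is formed: C3 and C4 of 8 lie β to nitrogen, never carry spin, and become C1 and C4 of 10 with the trans relation unchanged. The step needs recombination to outrun β-scission of the biradical into ethyl 3-methylbut-2-enoate and the allyl silyl ether, and to outrun isomerisation of 9 to a hydrazone; the singlet pair is born gauche inside the former ring, the gem-dimethyl group favours closure and removes the α-hydrogens on one side, and the silyl ether (no electron-rich arene) is inert to the oxidant.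

Step 5
Reactants: 10 ethyl (1S,4R)-4-{[(tert-butyldiphenylsilyl)oxy]methyl}-2,2-dimethylcyclobutane-1-carboxylate
Product: 11 (1S,4R)-4-{[(tert-butyldiphenylsilyl)oxy]methyl}-N-methoxy-N,2,2-trimethylcyclobutane-1-carboxamide
Conditions: MeNH(OMe)·HCl (1.6 equiv), i-PrMgCl (3.2 equiv), THF, −20 to 0 °C
Reagents that add atoms: N,O-dimethylhydroxylamine hydrochloride, CNOC.Cl
Why: The magnesium amide of N,O-dimethylhydroxylamine converts the hindered ester into the N-methoxy-N-methylamide (ester aminolysis) without touching the silyl ether or the trans ring substitution.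

Step 6
Reactants: 11 (1S,4R)-4-{[(tert-butyldiphenylsilyl)oxy]methyl}-N-methoxy-N,2,2-trimethylcyclobutane-1-carboxamide
Product: 12 1-[(1S,4R)-4-{[(tert-butyldiphenylsilyl)oxy]methyl}-2,2-dimethylcyclobutyl]ethan-1-one
Conditions: MeMgBr (1.5 equiv), THF, 0 °C; aq. NH4Cl
Reagents that add atoms: methylmagnesium bromide, C[Mg]Br
Why: The chelated tetrahedral adduct of the N-methoxy-N-methylamide survives until work-up (Weinreb ketone synthesis), so the methyl ketone forms without over-addition.

Step 7
Reactants: 12 1-[(1S,4R)-4-{[(tert-butyldiphenylsilyl)oxy]methyl}-2,2-dimethylcyclobutyl]ethan-1-one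
Product: 13 tert-butyl{[(1R,2R)-3,3-dimethyl-2-(prop-1-en-2-yl)cyclobutyl]methoxy}diphenylsilane
Conditions: Ph3PCH3Br, KOt-Bu, THF, 0 to 50 °C
Reagents that add atoms: methyltriphenylphosphonium bromide, C[P+](c1ccccc1)(c1ccccc1)c1ccccc1.[Br-]
Why: Wittig methylenation of the hindered methyl ketone gives the isopropenyl group, and because the α-carbon already has the thermodynamically preferred trans arrangement, enolisation by the ylide cannot erode it.

Step 8
Reactants: 13 tert-butyl{[(1R,2R)-3,3-dimethyl-2-(prop-1-en-2-yl)cyclobutyl]methoxy}diphenylsilane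
Product: 14 [(1R,2R)-3,3-dimethyl-2-(prop-1-en-2-yl)cyclobutyl]methanol
Conditions: Bu4NF, THF, rt
Reagents that add atoms: none
Why: Fluoride-mediated desilylation frees the primary alcohol under conditions that leave the 1,1-disubstituted alkene and the strained ring alone.

Step 9
Reactants: 14 [(1R,2R)-3,3-dimethyl-2-(prop-1-en-2-yl)cyclobutyl]methanol
Product: 15 (2R,3R)-3-(iodomethyl)-1,1-dimethyl-2-(prop-1-en-2-yl)cyclobutane
Conditions: I2, PPh3, imidazole, CH2Cl2, 0 °C to rt, dark
Reagents that add atoms: iodine, [I][I]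
Why: Appel-type iodination proceeds by SN2 displacement of an alkoxyphosphonium ion at the primary carbon, so no cyclobutylcarbinyl cation and hence no ring expansion can arise.

Step 10
Reactants: 16 phloroglucinol; 17 3-methylbut-2-enoic acid
Product: 18 5,7-dihydroxy-2,2-dimethylchroman-4-one
Conditions: P2O5–MeSO3H (1:10 w/w), 70 °C
Reagents that add atoms: none
Why: Friedel–Crafts acylation of the symmetrical triol followed by intramolecular oxa-Michael addition closes the pyranone, and symmetry allows only one constitutional isomer.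

Step 11
Reactants: 18 5,7-dihydroxy-2,2-dimethylchroman-4-one
Product: 19 7-[(tert-butyldimethylsilyl)oxy]-5-hydroxy-2,2-dimethylchroman-4-one
Conditions: t-BuMe2SiCl (1.05 equiv), imidazole, CH2Cl2, 0 °C
Reagents that add atoms: tert-butyl(chloro)dimethylsilane, CC(C)(C)[Si](C)(C)Cl
Why: The 5-OH is tied up in a hydrogen bond to the C4 carbonyl, so silyl ether formation should occur selectively at the more acidic and accessible 7-OH.

Step 12
Reactants: 19 7-[(tert-butyldimethylsilyl)oxy]-5-hydroxy-2,2-dimethylchroman-4-one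
Product: 20 7-[(tert-butyldimethylsilyl)oxy]-5-hydroxy-6-iodo-2,2-dimethylchroman-4-one
Conditions: BnMe3N·ICl2 (1.05 equiv), CaCO3, CH2Cl2–MeOH (5:2), rt
Reagents that add atoms: benzyltrimethylammonium dichloroiodate, C[N+](C)(C)Cc1ccccc1.Cl[I-]Cl
Why: Electrophilic aromatic iodination of a 5-hydroxy-7-alkoxy-type chromanone is directed ortho to the free chelated phenol, so iodine should enter C6 and leave C8 open.

Step 13
Reactants: 15 (2R,3R)-3-(iodomethyl)-1,1-dimethyl-2-(prop-1-en-2-yl)cyclobutane; 20 7-[(tert-butyldimethylsilyl)oxy]-5-hydroxy-6-iodo-2,2-dimethylchroman-4-one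
Product: 23 5,7-dihydroxy-2,2-dimethyl-6-{[(1S,2R)-3,3-dimethyl-2-(prop-1-en-2-yl)cyclobutyl]methyl}chroman-4-one, via borinate 21 (not isolated), via silyl ether 22 (not isolated)
Conditions: 15, 9-MeO-9-BBN (1.5 equiv), t-BuLi (2.05 equiv), Et2O–THF, −78 °C to rt; then 20, PdCl2(dppf) (5 mol%), AsPh3 (10 mol%), aq. K3PO4 (3 M), DMF, 45 °C; then Bu4NF, THF, 0 °C
Reagents that add atoms: none
Why: B-alkyl Suzuki–Miyaura coupling, in which iodine–lithium exchange with immediate capture by the borinic ester avoids any free radical or long-lived carbanion that could open the cyclobutylcarbinyl system; the ate complex transmetalates to the aryl–palladium iodide, and fluoride then removes the aryl silyl ether.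

Step 14
Reactants: 23 5,7-dihydroxy-2,2-dimethyl-6-{[(1S,2R)-3,3-dimethyl-2-(prop-1-en-2-yl)cyclobutyl]methyl}chroman-4-one; 24 (E)-hex-2-enal
Product: 26 δ-lactone onto O-7 of (3R)-3-(5,7-dihydroxy-2,2-dimethyl-4-oxo-6-{[(1S,2R)-3,3-dimethyl-2-(prop-1-en-2-yl)cyclobutyl]methyl}chroman-8-yl)hexanoic acid, via lactol 25 (not isolated)
Conditions: 24 (1.5 equiv), (S)-2-[diphenyl(trimethylsilyloxy)methyl]pyrrolidine (20 mol%), PhCO2H (20 mol%), CH2Cl2, 0 °C to rt; then N-methylmorpholine N-oxide, (n-Pr4N)[RuO4] (5 mol%), 4 Å sieves, CH2Cl2, rt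
Reagents that add atoms: none
Why: Iminium-catalysed Friedel–Crafts alkylation of the acidic phenol at C8, its only free ring position, followed by hemiacetal formation with the 7-OH; the (S)-catalyst shields one face of the enal so the new centre should be (R), and perruthenate-catalysed oxidation turns the lactol into the lactone.

Step 15
Reactants: 26 δ-lactone onto O-7 of (3R)-3-(5,7-dihydroxy-2,2-dimethyl-4-oxo-6-{[(1S,2R)-3,3-dimethyl-2-(prop-1-en-2-yl)cyclobutyl]methyl}chroman-8-yl)hexanoic acid; 27 3-methylbut-2-en-1-yl acetate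
Product: 28 (6S)-6-prenyl cyclohexa-2,4-dienone derived from 26 (C5 ketone; C6 quaternary with prenyl and the cyclobutylmethyl group; C7=C8 enol δ-lactone; pyranone and (4R)-propyl centre unchanged)
Conditions: 27 (1.5 equiv), [Pd(C3H5)Cl]2 (2.5 mol%), (1R,2R)-N,N'-bis[2-(diphenylphosphino)benzoyl]cyclohexane-1,2-diamine (7.5 mol%), Cs2CO3 (1.2 equiv), toluene, 0 °C to rt
Reagents that add atoms: none
Why: Proposed new method: zerovalent palladium ionises 27 to a 1,1-dimethylallyl complex, and the caesium 5-phenoxide of 26 (O-7 is blocked as the lactone) attacks through its ortho carbon C6 at the unsubstituted allyl terminus (Tsuji–Trost allylation); O-prenylation is reversible under the catalyst and C8 is shielded by the lactone ring, so the chiral pocket of the diamine-bisphosphine ligand rather than the remote stereocentres should choose the face and give (6S)-28; the closest known reaction types are the palladium-catalysed asymmetric allylic dearomatisation of 1-alkyl-2-naphthols and the base-mediated geminal prenylation of alkylated acylphloroglucinols.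

Step 16
Reactants: 28 (6S)-6-prenyl cyclohexa-2,4-dienone derived from 26
Product: 29 (3R)-3-[(6R)-5-hydroxy-2,2-dimethyl-6-{[(1S,2R)-3,3-dimethyl-2-(prop-1-en-2-yl)cyclobutyl]methyl}-6-(3-methylbut-2-en-1-yl)-4,7-dioxo-3,4,6,7-tetrahydro-2H-chromen-8-yl]hexanoic acid (CNP0358381.1)
Conditions: LiOH (2.5 equiv), THF–H2O (3:1), 0 °C; then 0.5 M HCl to pH 3
Reagents that add atoms: water, O
Why: Saponification of the enol lactone, an acyl enol ester far more labile than any other carbonyl present, releases the acid and the C7 oxygen; the vinylogous acid tautomerises to the 5-hydroxy-4,7-dioxo form, and as its enolate it should resist retro-oxa-Michael opening of the pyranone.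

**Compound list**

1 | ethyl (E)-4-oxobut-2-enoate | CCOC(=O)/C=C/C=O | starting material
2 | 2-nitropropane | CC(C)[N+](=O)[O-] | starting material
3 | ethyl (2S)-2-(2-nitropropan-2-yl)-4-oxobutanoate | CCOC(=O)[C@H](C(C)(C)[N+](=O)[O-])CC=O | intermediate
4 | formaldehyde | C=O | starting material
5 | ethyl (2S,3R)-3-formyl-4-hydroxy-2-(2-nitropropan-2-yl)butanoate | CCOC(=O)[C@H](C(C)(C)[N+](=O)[O-])[C@H](CO)C=O | intermediate (not isolated)
6 | ethyl (2S,3R)-4-[(tert-butyldiphenylsilyl)oxy]-3-formyl-2-(2-nitropropan-2-yl)butanoate | CCOC(=O)[C@H](C(C)(C)[N+](=O)[O-])[C@H](CO[Si](c1ccccc1)(c1ccccc1)C(C)(C)C)C=O | intermediate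
7 | ethyl (3S,4S)-4-{[(tert-butyldiphenylsilyl)oxy]methyl}-2,2-dimethyl-3,4-dihydro-2H-pyrrole-3-carboxylate (cyclic imine) | CCOC(=O)[C@H]1[C@H](CO[Si](c2ccccc2)(c2ccccc2)C(C)(C)C)C=NC1(C)C | intermediate (not isolated)
8 | ethyl (3S,4S)-4-{[(tert-butyldiphenylsilyl)oxy]methyl}-2,2-dimethylpyrrolidine-3-carboxylate (trans) | CCOC(=O)[C@H]1[C@H](CO[Si](c2ccccc2)(c2ccccc2)C(C)(C)C)CNC1(C)C | intermediate
9 | 1,1-diazene of 8 (pyrrolidin-1-ium-1-ylidene amide) | CCOC(=O)[C@H]1[C@H](CO[Si](c2ccccc2)(c2ccccc2)C(C)(C)C)C[N+](=[N-])C1(C)C | intermediate (not isolated)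
10 | ethyl (1S,4R)-4-{[(tert-butyldiphenylsilyl)oxy]methyl}-2,2-dimethylcyclobutane-1-carboxylate (trans) | CCOC(=O)[C@H]1[C@H](CO[Si](c2ccccc2)(c2ccccc2)C(C)(C)C)CC1(C)C | intermediate
11 | (1S,4R)-4-{[(tert-butyldiphenylsilyl)oxy]methyl}-N-methoxy-N,2,2-trimethylcyclobutane-1-carboxamide | CON(C)C(=O)[C@H]1[C@H](CO[Si](c2ccccc2)(c2ccccc2)C(C)(C)C)CC1(C)C | intermediate
12 | 1-[(1S,4R)-4-{[(tert-butyldiphenylsilyl)oxy]methyl}-2,2-dimethylcyclobutyl]ethan-1-one | CC(=O)[C@H]1[C@H](CO[Si](c2ccccc2)(c2ccccc2)C(C)(C)C)CC1(C)C | intermediate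
13 | tert-butyl{[(1R,2R)-3,3-dimethyl-2-(prop-1-en-2-yl)cyclobutyl]methoxy}diphenylsilane | C=C(C)[C@H]1[C@H](CO[Si](c2ccccc2)(c2ccccc2)C(C)(C)C)CC1(C)C | intermediate
14 | [(1R,2R)-3,3-dimethyl-2-(prop-1-en-2-yl)cyclobutyl]methanol | C=C(C)[C@H]1[C@H](CO)CC1(C)C | intermediate
15 | (2R,3R)-3-(iodomethyl)-1,1-dimethyl-2-(prop-1-en-2-yl)cyclobutane | C=C(C)[C@H]1[C@H](CI)CC1(C)C | intermediate
16 | phloroglucinol (benzene-1,3,5-triol) | Oc1cc(O)cc(O)c1 | starting material
17 | 3-methylbut-2-enoic acid | CC(C)=CC(=O)O | starting material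
18 | 5,7-dihydroxy-2,2-dimethylchroman-4-one | CC1(C)CC(=O)c2c(O)cc(O)cc2O1 | intermediate
19 | 7-[(tert-butyldimethylsilyl)oxy]-5-hydroxy-2,2-dimethylchroman-4-one | CC1(C)CC(=O)c2c(O)cc(O[Si](C)(C)C(C)(C)C)cc2O1 | intermediate
20 | 7-[(tert-butyldimethylsilyl)oxy]-5-hydroxy-6-iodo-2,2-dimethylchroman-4-one | CC1(C)CC(=O)c2c(O)c(I)c(O[Si](C)(C)C(C)(C)C)cc2O1 | intermediate
21 | lithium 9-methoxy-9-{[(1R,2R)-3,3-dimethyl-2-(prop-1-en-2-yl)cyclobutyl]methyl}-9-boranuidabicyclo[3.3.1]nonane (borinate ate complex) | [Li+].C=C(C)[C@H]1[C@H](C[B-]2(OC)C3CCCC2CCC3)CC1(C)C | intermediate (not isolated)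
22 | 7-[(tert-butyldimethylsilyl)oxy]-5-hydroxy-2,2-dimethyl-6-{[(1S,2R)-3,3-dimethyl-2-(prop-1-en-2-yl)cyclobutyl]methyl}chroman-4-one | C=C(C)[C@H]1[C@H](Cc2c(O[Si](C)(C)C(C)(C)C)cc3OC(C)(C)CC(=O)c3c2O)CC1(C)C | intermediate (not isolated)
23 | 5,7-dihydroxy-2,2-dimethyl-6-{[(1S,2R)-3,3-dimethyl-2-(prop-1-en-2-yl)cyclobutyl]methyl}chroman-4-one | C=C(C)[C@H]1[C@H](Cc2c(O)cc3OC(C)(C)CC(=O)c3c2O)CC1(C)C | intermediate
24 | (E)-hex-2-enal | CCC/C=C/C=O | starting material
25 | lactol (cyclic hemiacetal on O-7, both anomers) of (3R)-3-(5,7-dihydroxy-2,2-dimethyl-4-oxo-6-{[(1S,2R)-3,3-dimethyl-2-(prop-1-en-2-yl)cyclobutyl]methyl}chroman-8-yl)hexanal | C=C(C)[C@H]1[C@H](Cc2c(O)c3C(=O)CC(C)(C)Oc3c3c2OC(O)C[C@H]3CCC)CC1(C)C | intermediate (not isolated)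
26 | δ-lactone onto O-7 of (3R)-3-(5,7-dihydroxy-2,2-dimethyl-4-oxo-6-{[(1S,2R)-3,3-dimethyl-2-(prop-1-en-2-yl)cyclobutyl]methyl}chroman-8-yl)hexanoic acid | C=C(C)[C@H]1[C@H](Cc2c(O)c3C(=O)CC(C)(C)Oc3c3c2OC(=O)C[C@H]3CCC)CC1(C)C | intermediate
27 | 3-methylbut-2-en-1-yl acetate (prenyl acetate) | CC(=O)OCC=C(C)C | starting material
28 | (6S)-6-prenyl cyclohexa-2,4-dienone derived from 26 (enol δ-lactone of 29 through O-7, C5 ketone) | C=C(C)[C@H]1[C@H](C[C@@]2(CC=C(C)C)C(=O)C3=C(OC(C)(C)CC3=O)C4=C2OC(=O)C[C@H]4CCC)CC1(C)C | intermediate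
29 | (3R)-3-[(6R)-5-hydroxy-2,2-dimethyl-6-{[(1S,2R)-3,3-dimethyl-2-(prop-1-en-2-yl)cyclobutyl]methyl}-6-(3-methylbut-2-en-1-yl)-4,7-dioxo-3,4,6,7-tetrahydro-2H-chromen-8-yl]hexanoic acid | C=C(C)[C@H]1[C@H](C[C@]2(CC=C(C)C)C(=O)C([C@H](CCC)CC(=O)O)=C3OC(C)(C)CC(=O)C3=C2O)CC1(C)C | target

**Step count and risks**

Total: 16 steps. Longest linear sequence: 13 steps (steps 1–9, then 13–16); the chromanone branch (steps 10–12) joins at step 13.

Steps most likely to fail:

Step 4. The 1,4-biradical may break at its central bond into two alkenes, or the diazene may isomerise to a hydrazone, before the ring closes; slow nitrogen transfer to the hindered amine in a hot, oxidising medium would make both worse. The fallback uses known chemistry, sets out from pyrrolidine 8 and returns at cyclobutane 10. It builds the N–N bond stepwise and releases nitrogen in the cold. Nitrosation of 8 (NaNO2, aqueous AcOH, 0 °C) should give the N-nitrosopyrrolidine F1. Reduction with Zn dust in aqueous AcOH at 10 °C should give the 1-aminopyrrolidine F2. Oxidation of F2 with t-BuOCl and Et3N in Et2O at −78 °C (oxidation of a 1,1-dialkylhydrazine, Overberger–Lombardino type) generates diazene 9 without acid or excess oxidant, and 9 should lose nitrogen on warming to give 10.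

Step 15. Face selection at C6 may be poor if the ligand cannot override the substrate, and O-prenylation or attack at C8 may take material away. The fallback uses known chemistry, sets out from lactone 26 and returns at the target 29, bypassing 28. Aqueous KOH (3 equiv, 0 °C) opens the lactone to the salt of the hydroxy acid F3. Prenyl bromide then alkylates the phloroglucinol-type anion at the alkyl-bearing C6, the classical geminal prenylation of alkylated acylphloroglucinols in aqueous base. Acidification should give 29 together with its C6 epimer F4, to be separated by preparative HPLC.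

Step 14. The acyl-deactivated phenol may add too slowly to the iminium ion, so that uncatalysed addition or self-condensation of the enal takes over and the selectivity at the side-chain centre drops. The fallback uses known chemistry, sets out from diphenol 23 and returns at lactone 26. Butanal and 2,2-dimethyl-1,3-dioxane-4,6-dione (Meldrum's acid) with Et3N in MeCN should form the Knoevenagel product 5-butylidene-2,2-dimethyl-1,3-dioxane-4,6-dione F5. Conjugate addition of C8 of 23 to F5 and lactonisation at 60 °C, with loss of acetone and carbon dioxide, should give 26 and its propyl epimer F6 (the 4-epi lactone). The side-chain centre is not controlled on this path, and the two lactones are separated by chromatography.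

Further compounds
F1 | step 4 | ethyl (3S,4S)-4-{[(tert-butyldiphenylsilyl)oxy]methyl}-2,2-dimethyl-1-nitrosopyrrolidine-3-carboxylate | CCOC(=O)[C@H]1[C@H](CO[Si](c2ccccc2)(c2ccccc2)C(C)(C)C)CN(N=O)C1(C)C
F2 | step 4 | ethyl (3S,4S)-1-amino-4-{[(tert-butyldiphenylsilyl)oxy]methyl}-2,2-dimethylpyrrolidine-3-carboxylate | CCOC(=O)[C@H]1[C@H](CO[Si](c2ccccc2)(c2ccccc2)C(C)(C)C)CN(N)C1(C)C
F3 | step 15 | (3R)-3-(5,7-dihydroxy-2,2-dimethyl-4-oxo-6-{[(1S,2R)-3,3-dimethyl-2-(prop-1-en-2-yl)cyclobutyl]methyl}chroman-8-yl)hexanoic acid | C=C(C)[C@H]1[C@H](Cc2c(O)c3C(=O)CC(C)(C)Oc3c([C@H](CCC)CC(=O)O)c2O)CC1(C)C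
F4 | step 15 | C6 epimer of 29 ((6S) at the quaternary carbon) | C=C(C)[C@H]1[C@H](C[C@@]2(CC=C(C)C)C(=O)C([C@H](CCC)CC(=O)O)=C3OC(C)(C)CC(=O)C3=C2O)CC1(C)C
F5 | step 14 | 5-butylidene-2,2-dimethyl-1,3-dioxane-4,6-dione | CCCC=C1C(=O)OC(C)(C)OC1=O
F6 | step 14 | propyl epimer of 26 ((S) at the lactone C4) | C=C(C)[C@H]1[C@H](Cc2c(O)c3C(=O)CC(C)(C)Oc3c3c2OC(=O)C[C@@H]3CCC)CC1(C)C
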